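Last cut: the four benzyl ethers of target 1. Before it, C3–C4 and O1–C2 of both chromans are cut together, because in each chroman C4 is a bare CH2 on C4a and C2 is a gem-dimethyl carbon on O1, the retron of an ortho-quinone methide (C4=C4a–C8a=O1) plus 2-methylpropene.
Further cuts: the two C4 hydroxymethyl carbons, the two C8–acyl bonds, the methine C–H bond, the methine–alkyl bond, and the two aryl–carbonyl bonds of a benzophenone built from two silyl ethers of 3,5-bis(benzyloxy)phenol.
Forward: the benzene rings are bought; the central carbon is joined to ring A (formylation), ring B (aryllithium addition) and the 5-methylhexyl chain (Grignard addition); the acyl groups go on ring B, then ring A; both dihydropyran rings close together in the key step, each taking up one molecule of 2-methylpropene; hydrogenolysis ends the route.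
Stereochemistry: the (R)-methine comes from chiral-phosphoric-acid transfer hydrogenation of a para-quinone methide in which ring B is the quinoid ring and ring A (O1 silylated) the pendant aryl; the (R)-α-methyl centre is bought as (R)-2-methylbutanoic acid.

Key step: step 13

Remarks and assumptions
- Ring A is the ring that ends with the 2-methylbutanoyl group, ring B the one with the isobutyryl group. Chroman numbering (O1, C2, C3, C4, C4a, C5–C8, C8a) is used for both rings even before the pyran rings exist.
- Which antipode of the phosphoric acid gives the (R)-methine must be fixed in a pilot run.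
- The methine keeps one spatial arrangement from step 7 onward. Its CIP letter is S in 17 and 18 only because acylated ring B outranks ring A there.
- The acyl groups are put on by magnesium-template C-acylation rather than by a Lewis-acid Fries shift, because an intermolecular acyl transfer to the other ring would amount to inverting the methine.
- The 5-methylhexyl chain is brought in as the Grignard reagent of commercial 1-bromo-5-methylhexane and added to a diaryl ketone.
- Steps 12 and 13 each act once on ring A and once on ring B, so two equivalents of formaldehyde and two equivalents of 2-methylpropene end up in the product.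

Step 1
Reactants: 2 3,5-bis(benzyloxy)phenol
Product: 3 [3,5-bis(benzyloxy)phenoxy]tri(propan-2-yl)silane
Conditions: i-Pr3SiCl, imidazole, DMF, rt
Reagents that add atoms: chlorotri(propan-2-yl)silane, CC(C)[Si](Cl)(C(C)C)C(C)C
Why: Imidazole-promoted O-silylation of a phenol is routine, and the bulky triisopropylsilyl ether is chosen because it does not direct lithiation and should outlast the later base and Grignard steps.

Step 2
Reactants: 3 [3,5-bis(benzyloxy)phenoxy]tri(propan-2-yl)silane
Product: 5 2,6-bis(benzyloxy)-4-[tri(propan-2-yl)silyloxy]benzaldehyde, via ring A aryllithium 4 (not isolated)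
Conditions: n-BuLi, THF, 0 °C; DMF, −78 °C → rt; H2O
Reagents that add atoms: N,N-dimethylformamide, CN(C)C=O
Why: Directed ortho-metalation should occur at the carbon between the two benzyloxy groups (the silyloxy group is a poor director and shields its neighbours), and formylation of the aryllithium with DMF puts the future methine carbon para to O1, a site that electrophilic substitution of the free phenol would not select cleanly.

Step 3
Reactants: 2 3,5-bis(benzyloxy)phenol
Product: 6 [3,5-bis(benzyloxy)phenoxy](tert-butyl)dimethylsilane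
Conditions: t-BuMe2SiCl, imidazole, DMF, rt
Reagents that add atoms: tert-butyl(chloro)dimethylsilane, CC(C)(C)[Si](C)(C)Cl
Why: The same O-silylation, with the tert-butyldimethylsilyl group chosen because its aryl ether is cleaved by carbonate in methanol while the triisopropylsilyl ether of ring A stays.

Step 4
Reactants: 6 [3,5-bis(benzyloxy)phenoxy](tert-butyl)dimethylsilane; 5 2,6-bis(benzyloxy)-4-[tri(propan-2-yl)silyloxy]benzaldehyde
Product: 8 rac-{2,6-bis(benzyloxy)-4-[tert-butyl(dimethyl)silyloxy]phenyl}{2,6-bis(benzyloxy)-4-[tri(propan-2-yl)silyloxy]phenyl}methanol, via ring B aryllithium 7 (not isolated)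
Conditions: 6, n-BuLi, THF, 0 °C; then 5, −78 °C → rt; H2O
Reagents that add atoms: none
Why: Directed ortho-metalation as in step 2 followed by 1,2-addition of the aryllithium to the aldehyde, the usual route to bis(2,6-dialkoxyphenyl)methanols; the carbinol centre forms racemic and is removed in step 5.

Step 5
Reactants: 8 the diaryl methanol
Product: 9 {2,6-bis(benzyloxy)-4-[tert-butyl(dimethyl)silyloxy]phenyl}{2,6-bis(benzyloxy)-4-[tri(propan-2-yl)silyloxy]phenyl}methanone
Conditions: Pr4N[RuO4] (5 mol%), N-methylmorpholine N-oxide, 4 Å MS, CH2Cl2, rt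
Reagents that add atoms: none
Why: Ley–Griffith oxidation of a secondary benzylic alcohol under neutral conditions, chosen so that the very electron-rich benzhydrol is not ionised by acid.

Step 6
Reactants: 9 the benzophenone; 10 1-bromo-5-methylhexane
Product: 13 rac-3,5-bis(benzyloxy)-4-(1-{2,6-bis(benzyloxy)-4-[tri(propan-2-yl)silyloxy]phenyl}-1-hydroxy-6-methylheptyl)phenol, via (5-methylhexyl)magnesium bromide 11 (not isolated), via silylated tertiary carbinol 12 (not isolated)
Conditions: 10, Mg, THF; CeCl3 (anhydrous), THF, −78 °C, then 9, −78 → 0 °C; H2O; crude 12, K2CO3, MeOH–THF, 0 °C → rt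
Reagents that add atoms: none
Why: Cerium chloride-modified Grignard addition to a hindered, non-enolisable diaryl ketone (the cerium reagent should suppress reduction and attack on the ortho alkoxy groups), then base-mediated methanolysis of the aryl tert-butyldimethylsilyl ether, which is much faster than that of the aryl triisopropylsilyl ether; the tertiary centre is racemic and is reset in step 7.

Step 7
Reactants: 13 the ring B phenol tertiary carbinol
Product: 14 3,5-bis(benzyloxy)-4-[(1R)-1-{2,6-bis(benzyloxy)-4-[tri(propan-2-yl)silyloxy]phenyl}-6-methylheptyl]phenol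
Conditions: TRIP [3,3′-bis(2,4,6-triisopropylphenyl)-1,1′-binaphthyl-2,2′-diyl hydrogen phosphate, 10 mol%, antipode giving the (R)-methine], Hantzsch ester (diethyl 2,6-dimethyl-1,4-dihydropyridine-3,5-dicarboxylate, 1.5 equiv), CH2Cl2, rt
Reagents that add atoms: none
Why: Organocatalytic asymmetric transfer hydrogenation of a para-quinone methide formed in situ, in which the acid dehydrates the para-hydroxybenzylic alcohol to the quinone methide of ring B (ring A cannot take this role because its O1 is silylated, and any alkene or methyl ether formed alongside 13 enters the same intermediate) and the phosphate, bound to the quinone oxygen and to the N–H of the dihydropyridine, should guide hydride to one face of the exocyclic carbon and so set the methine as (R).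

Step 8
Reactants: 14 the (R)-diarylheptane phenol; 15 2-methylpropanoyl chloride
Product: 17 1-{2,4-bis(benzyloxy)-3-[(1S)-1-{2,6-bis(benzyloxy)-4-[tri(propan-2-yl)silyloxy]phenyl}-6-methylheptyl]-6-hydroxyphenyl}-2-methylpropan-1-one, via bromomagnesium phenolate 16 (not isolated)
Conditions: EtMgBr (1.0 equiv), toluene–Et2O, 0 °C; then 15, 0 → 60 °C; H2O
Reagents that add atoms: none
Why: Metal-template (ortho-coordinated) C-acylation of a bromomagnesium phenolate with an acyl chloride, in which the magnesium-bound acyl chloride is delivered to the carbon ortho to O1 (para is blocked and the two ortho carbons are equivalent), while silylated ring A has no phenolate and should stay unacylated.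

Step 9
Reactants: 17 the ring B ketone silyl ether
Product: 18 1-{2,4-bis(benzyloxy)-3-[(1S)-1-[2,6-bis(benzyloxy)-4-hydroxyphenyl]-6-methylheptyl]-6-hydroxyphenyl}-2-methylpropan-1-one
Conditions: Bu4NF, AcOH, THF, 0 °C → rt
Reagents that add atoms: none
Why: Fluoride cleavage of the aryl triisopropylsilyl ether, buffered with acetic acid so that no strongly basic phenoxide is present beside the ketone.

Step 10
Reactants: 19 (2R)-2-methylbutanoic acid
Product: 20 (2R)-2-methylbutanoyl chloride
Conditions: (COCl)2, DMF (cat.), CH2Cl2, 0 °C → rt; volatiles removed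
Reagents that add atoms: oxalyl chloride, O=C(Cl)C(=O)Cl
Why: Acid chloride formation through the Vilsmeier-type chloroiminium salt, run without amine base so that no ketene can form and the α-centre keeps its configuration.

Step 11
Reactants: 18 the bisphenol mono-ketone; 20 (2R)-2-methylbutanoyl chloride
Product: 22 (2R)-1-{2,4-bis(benzyloxy)-3-[(1R)-1-[2,6-bis(benzyloxy)-4-hydroxy-3-(2-methylpropanoyl)phenyl]-6-methylheptyl]-6-hydroxyphenyl}-2-methylbutan-1-one, via bis(bromomagnesium) phenolate 21 (not isolated)
Conditions: EtMgBr (2.0 equiv), toluene–Et2O, 0 °C; then 20 (1.05 equiv), 0 → 50 °C; H2O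
Reagents that add atoms: none
Why: The same metal-template C-acylation, now on ring A, whose phenolate is the more nucleophilic one because the ring B phenolate is chelated to and deactivated by its own ketone; the α-stereocentre is carried in unchanged from 20.

Step 12
Reactants: 22 the bis-ketone
Product: 23 (2R)-1-{2,4-bis(benzyloxy)-3-[(1R)-1-[2,6-bis(benzyloxy)-4-hydroxy-3-(hydroxymethyl)-5-(2-methylpropanoyl)phenyl]-6-methylheptyl]-6-hydroxy-5-(hydroxymethyl)phenyl}-2-methylbutan-1-one
Conditions: 37% aq. CH2O (excess), K2CO3, THF–H2O, 0 °C → rt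
Reagents that add atoms: formaldehyde (first equivalent for ring A), C=O; formaldehyde (second equivalent for ring B), C=O
Why: Lederer–Manasse hydroxymethylation of each phenoxide at its only free ring carbon (ortho to O1), one molecule of formaldehyde per ring, with excess formaldehyde at low temperature so that the benzylic alcohols should not go on to methylene bridges, and with the phenoxide form of each hydroxy ketone damping enolisation at the α-centre.

Step 13
Reactants: 23 the bis(ortho-hydroxybenzyl alcohol); 24 2-methylpropene (first equivalent, taken up by ring A)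
Product: 28 tetra-O-benzyl ether of 1, via ring A ortho-quinone methide 25 (not isolated), via ring A monochroman 26 (not isolated), via ring B ortho-quinone methide 27 (not isolated)
Conditions: 24 (large excess, condensed), toluene, sealed vessel, 150 °C
Reagents that add atoms: 2-methylpropene (second equivalent of 24 for ring B), CC(C)=C
Why: Thermal loss of water from each ortho-hydroxybenzyl alcohol (O1–H and the C4 carbinol) gives an acyl-substituted ortho-quinone methide (C4=C4a–C8a=O1), an electron-poor oxadiene that should add 2-methylpropene in an asynchronous inverse-demand hetero-Diels–Alder reaction; the closest known reaction type is the thermal chroman synthesis from salicyl alcohols and alkenes. Each dihydropyran ring closes by a (4+2) cycloaddition that forms C3–C4 and O1–C2 on the same ring in one event, the two rings reacting independently and each consuming one molecule of the alkene, so that the overall equation is 23 plus two 2-methylpropene giving 28 and two water (the order written, ring A first, is arbitrary). No stereocentre is created, since C2 carries two methyls and C3 and C4 are CH2, and the two existing centres should be untouched because neither acid nor base is present. Two kinds of regioselectivity are needed: the oxygen that enters the ring is fixed because O1–H is the only free hydroxyl ortho to each CH2OH (O5 and O7 are benzylated), and the alkene orientation is fixed by its polarisation, the CH2 terminus bonding to the electrophilic methylene so that charge builds at the tertiary carbon captured by O1. The large excess of alkene in a closed vessel is there to outrun self-condensation of the quinone methide.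

Step 14
Reactants: 28 tetra-O-benzyl ether of 1
Product: 1 (2R)-1-{5,7-dihydroxy-6-[(1R)-1-[5,7-dihydroxy-2,2-dimethyl-8-(2-methylpropanoyl)-3,4-dihydro-2H-chromen-6-yl]-6-methylheptyl]-2,2-dimethyl-3,4-dihydro-2H-chromen-8-yl}-2-methylbutan-1-one
Conditions: H2 (1 atm), Pd/C (10% palladium on carbon), EtOAc–EtOH, rt
Reagents that add atoms: none
Why: Hydrogenolysis of the four aryl benzyl ethers over palladium on carbon under neutral conditions, which should leave the chroman ethers, the hindered aryl ketones and both stereocentres untouched.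

Compound list
1 | (2R)-1-{5,7-dihydroxy-6-[(1R)-1-[5,7-dihydroxy-2,2-dimethyl-8-(2-methylpropanoyl)-3,4-dihydro-2H-chromen-6-yl]-6-methylheptyl]-2,2-dimethyl-3,4-dihydro-2H-chromen-8-yl}-2-methylbutan-1-one | CC[C@@H](C)C(=O)c1c(O)c([C@H](CCCCC(C)C)c2c(O)c3c(c(C(=O)C(C)C)c2O)OC(C)(C)CC3)c(O)c2c1OC(C)(C)CC2 | target
2 | 3,5-bis(benzyloxy)phenol | Oc1cc(OCc2ccccc2)cc(OCc2ccccc2)c1 | starting material
3 | [3,5-bis(benzyloxy)phenoxy]tri(propan-2-yl)silane | CC(C)[Si](Oc1cc(OCc2ccccc2)cc(OCc2ccccc2)c1)(C(C)C)C(C)C | intermediate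
4 | 2,6-bis(benzyloxy)-4-[tri(propan-2-yl)silyloxy]phenyllithium (ring A aryllithium) | [Li]c1c(OCc2ccccc2)cc(O[Si](C(C)C)(C(C)C)C(C)C)cc1OCc1ccccc1 | intermediate (not isolated)
5 | 2,6-bis(benzyloxy)-4-[tri(propan-2-yl)silyloxy]benzaldehyde | O=Cc1c(OCc2ccccc2)cc(O[Si](C(C)C)(C(C)C)C(C)C)cc1OCc1ccccc1 | intermediate
6 | [3,5-bis(benzyloxy)phenoxy](tert-butyl)dimethylsilane | CC(C)(C)[Si](C)(C)Oc1cc(OCc2ccccc2)cc(OCc2ccccc2)c1 | intermediate
7 | 2,6-bis(benzyloxy)-4-[tert-butyl(dimethyl)silyloxy]phenyllithium (ring B aryllithium) | [Li]c1c(OCc2ccccc2)cc(O[Si](C)(C)C(C)(C)C)cc1OCc1ccccc1 | intermediate (not isolated)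
8 | rac-{2,6-bis(benzyloxy)-4-[tert-butyl(dimethyl)silyloxy]phenyl}{2,6-bis(benzyloxy)-4-[tri(propan-2-yl)silyloxy]phenyl}methanol | OC(c1c(OCc2ccccc2)cc(O[Si](C)(C)C(C)(C)C)cc1OCc1ccccc1)c1c(OCc2ccccc2)cc(O[Si](C(C)C)(C(C)C)C(C)C)cc1OCc1ccccc1 | intermediate
9 | {2,6-bis(benzyloxy)-4-[tert-butyl(dimethyl)silyloxy]phenyl}{2,6-bis(benzyloxy)-4-[tri(propan-2-yl)silyloxy]phenyl}methanone | O=C(c1c(OCc2ccccc2)cc(O[Si](C)(C)C(C)(C)C)cc1OCc1ccccc1)c1c(OCc2ccccc2)cc(O[Si](C(C)C)(C(C)C)C(C)C)cc1OCc1ccccc1 | intermediate
10 | 1-bromo-5-methylhexane | CC(C)CCCCBr | starting material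
11 | (5-methylhexyl)magnesium bromide | CC(C)CCCC[Mg]Br | intermediate (not isolated)
12 | rac-1-{2,6-bis(benzyloxy)-4-[tert-butyl(dimethyl)silyloxy]phenyl}-1-{2,6-bis(benzyloxy)-4-[tri(propan-2-yl)silyloxy]phenyl}-6-methylheptan-1-ol | CC(C)CCCCC(O)(c1c(OCc2ccccc2)cc(O[Si](C)(C)C(C)(C)C)cc1OCc1ccccc1)c1c(OCc2ccccc2)cc(O[Si](C(C)C)(C(C)C)C(C)C)cc1OCc1ccccc1 | intermediate (not isolated)
13 | rac-3,5-bis(benzyloxy)-4-(1-{2,6-bis(benzyloxy)-4-[tri(propan-2-yl)silyloxy]phenyl}-1-hydroxy-6-methylheptyl)phenol | CC(C)CCCCC(O)(c1c(OCc2ccccc2)cc(O)cc1OCc1ccccc1)c1c(OCc2ccccc2)cc(O[Si](C(C)C)(C(C)C)C(C)C)cc1OCc1ccccc1 | intermediate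
14 | 3,5-bis(benzyloxy)-4-[(1R)-1-{2,6-bis(benzyloxy)-4-[tri(propan-2-yl)silyloxy]phenyl}-6-methylheptyl]phenol | CC(C)[Si](Oc1cc(OCc2ccccc2)c([C@H](CCCCC(C)C)c2c(OCc3ccccc3)cc(O)cc2OCc2ccccc2)c(OCc2ccccc2)c1)(C(C)C)C(C)C | intermediate
15 | 2-methylpropanoyl chloride (isobutyryl chloride) | CC(C)C(=O)Cl | starting material
16 | bromomagnesium phenolate of 14 (ring B O1–MgBr; stereocentre as in 14) | CC(C)[Si](Oc1cc(OCc2ccccc2)c([C@H](CCCCC(C)C)c2c(OCc3ccccc3)cc(O[Mg]Br)cc2OCc2ccccc2)c(OCc2ccccc2)c1)(C(C)C)C(C)C | intermediate (not isolated)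
17 | 1-{2,4-bis(benzyloxy)-3-[(1S)-1-{2,6-bis(benzyloxy)-4-[tri(propan-2-yl)silyloxy]phenyl}-6-methylheptyl]-6-hydroxyphenyl}-2-methylpropan-1-one | CC(C)[Si](Oc1cc(OCc2ccccc2)c([C@H](CCCCC(C)C)c2c(OCc3ccccc3)cc(O)c(C(=O)C(C)C)c2OCc2ccccc2)c(OCc2ccccc2)c1)(C(C)C)C(C)C | intermediate
18 | 1-{2,4-bis(benzyloxy)-3-[(1S)-1-[2,6-bis(benzyloxy)-4-hydroxyphenyl]-6-methylheptyl]-6-hydroxyphenyl}-2-methylpropan-1-one | Oc1cc(OCc2ccccc2)c([C@H](CCCCC(C)C)c2c(OCc3ccccc3)cc(O)c(C(=O)C(C)C)c2OCc2ccccc2)c(OCc2ccccc2)c1 | intermediate
19 | (2R)-2-methylbutanoic acid | CC[C@@H](C)C(=O)O | starting material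
20 | (2R)-2-methylbutanoyl chloride | CC[C@@H](C)C(=O)Cl | intermediate
21 | bis(bromomagnesium) phenolate of 18 (stereocentre as in 18) | Br[Mg]Oc1cc(OCc2ccccc2)c([C@H](CCCCC(C)C)c2c(OCc3ccccc3)cc(O[Mg]Br)c(C(=O)C(C)C)c2OCc2ccccc2)c(OCc2ccccc2)c1 | intermediate (not isolated)
22 | (2R)-1-{2,4-bis(benzyloxy)-3-[(1R)-1-[2,6-bis(benzyloxy)-4-hydroxy-3-(2-methylpropanoyl)phenyl]-6-methylheptyl]-6-hydroxyphenyl}-2-methylbutan-1-one | CC[C@@H](C)C(=O)c1c(OCc2ccccc2)c([C@H](CCCCC(C)C)c2c(OCc3ccccc3)cc(O)c(C(=O)C(C)C)c2OCc2ccccc2)c(OCc2ccccc2)cc1O | intermediate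
23 | (2R)-1-{2,4-bis(benzyloxy)-3-[(1R)-1-[2,6-bis(benzyloxy)-4-hydroxy-3-(hydroxymethyl)-5-(2-methylpropanoyl)phenyl]-6-methylheptyl]-6-hydroxy-5-(hydroxymethyl)phenyl}-2-methylbutan-1-one | CC[C@@H](C)C(=O)c1c(OCc2ccccc2)c([C@H](CCCCC(C)C)c2c(OCc3ccccc3)c(CO)c(O)c(C(=O)C(C)C)c2OCc2ccccc2)c(OCc2ccccc2)c(CO)c1O | intermediate
24 | 2-methylpropene | CC(C)=C | starting material
25 | ring A ortho-quinone methide of 23 (6-methylenecyclohexa-2,4-dienone form of ring A; ring B still the benzylic alcohol; stereocentres as in 23) | CC[C@@H](C)C(=O)C1=C(OCc2ccccc2)C([C@H](CCCCC(C)C)c2c(OCc3ccccc3)c(CO)c(O)c(C(=O)C(C)C)c2OCc2ccccc2)=C(OCc2ccccc2)C(=C)C1=O | intermediate (not isolated)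
26 | ring A monochroman (ring A closed; ring B still the ortho-hydroxybenzyl alcohol; stereocentres as in 23) | CC[C@@H](C)C(=O)c1c(OCc2ccccc2)c([C@H](CCCCC(C)C)c2c(OCc3ccccc3)c(CO)c(O)c(C(=O)C(C)C)c2OCc2ccccc2)c(OCc2ccccc2)c2c1OC(C)(C)CC2 | intermediate (not isolated)
27 | ring B ortho-quinone methide of 26 (stereocentres as in 23) | CC[C@@H](C)C(=O)c1c(OCc2ccccc2)c([C@H](CCCCC(C)C)C2=C(OCc3ccccc3)C(=C)C(=O)C(C(=O)C(C)C)=C2OCc2ccccc2)c(OCc2ccccc2)c2c1OC(C)(C)CC2 | intermediate (not isolated)
28 | tetra-O-benzyl ether of 1: (2R)-1-{5,7-bis(benzyloxy)-6-[(1R)-1-[5,7-bis(benzyloxy)-2,2-dimethyl-8-(2-methylpropanoyl)-3,4-dihydro-2H-chromen-6-yl]-6-methylheptyl]-2,2-dimethyl-3,4-dihydro-2H-chromen-8-yl}-2-methylbutan-1-one | CC[C@@H](C)C(=O)c1c(OCc2ccccc2)c([C@H](CCCCC(C)C)c2c(OCc3ccccc3)c3c(c(C(=O)C(C)C)c2OCc2ccccc2)OC(C)(C)CC3)c(OCc2ccccc2)c2c1OC(C)(C)CC2 | intermediate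

Total step count: 14.
Longest linear sequence: 12 steps (2 → 3 → 5 → 8 → 9 → 13 → 14 → 17 → 18 → 22 → 23 → 28 → 1; steps 1, 2, 4, 5, 6, 7, 8, 9, 11, 12, 13, 14).

Steps most likely to fail

Step 7. The carbon to be reduced is flanked by four ortho benzyloxy groups, so ionisation to the quinone methide may be slow, the substrate may rest as the alkene, and hydride delivery may be poorly face-selective. The fallback sets out from 13 and returns at 14. Ionic hydrogenation of 13 with Et3SiH and CF3CO2H in CH2Cl2 at −40 °C should give the racemic diarylheptane F1. Preparative chromatography on a chiral stationary phase (supercritical CO2 with an alcohol modifier) then separates the enantiomers; the (S)-enantiomer F2 is put aside and the (R)-enantiomer is 14.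

Step 11. The magnesium phenolate may be acylated on oxygen instead of carbon, and the acid chloride or the new ketone may enolise on magnesium, eroding the α-centre. The fallback sets out from 18 and returns at 22. N-Iodosuccinimide (1 equiv, CH2Cl2, −20 °C) should iodinate ring A ortho to its free, unchelated hydroxyl and give the ring A iodophenol F3. Steglich esterification of that hydroxyl with 19 (DCC, DMAP, CH2Cl2, 0 °C) gives the ring A aryl ester F4. i-PrMgCl·LiCl (2.1 equiv, THF, −40 °C) then deprotonates the ring B phenol and exchanges iodine for magnesium, and the arylmagnesium attacks the neighbouring ester carbonyl in an anionic Fries-type 1,3 O→C acyl shift; work-up gives 22. This transfer is intramolecular, so the acyl group stays on ring A.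

Step 13. Self-condensation of the quinone methides may outrun cycloaddition to a volatile, unactivated alkene, the second ring may close incompletely, and prolonged heating may erode the α-centre. The fallback sets out from 22 and returns at 1. Phenylboronic acid-templated chromene annulation of each phenol with 3-methylbut-2-enal (PhB(OH)2, propanoic acid cat., toluene, reflux with removal of water) should give the bis(2,2-dimethyl-2H-chromene) F5, with O1 and C4a of each ring joined through a C4=C3–C2 unit. Hydrogenation over Pd/C (H2, EtOAc–EtOH, rt) then saturates both C3=C4 bonds and removes the four benzyl groups in one operation to give 1.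

Further compounds
F1 | step 7 | racemic 14: rac-3,5-bis(benzyloxy)-4-(1-{2,6-bis(benzyloxy)-4-[tri(propan-2-yl)silyloxy]phenyl}-6-methylheptyl)phenol | CC(C)[Si](Oc1cc(OCc2ccccc2)c(C(CCCCC(C)C)c2c(OCc3ccccc3)cc(O)cc2OCc2ccccc2)c(OCc2ccccc2)c1)(C(C)C)C(C)C
F2 | step 7 | (S)-enantiomer of 14 | CC(C)[Si](Oc1cc(OCc2ccccc2)c([C@@H](CCCCC(C)C)c2c(OCc3ccccc3)cc(O)cc2OCc2ccccc2)c(OCc2ccccc2)c1)(C(C)C)C(C)C
F3 | step 11 | ring A iodophenol: 18 with iodine ortho to the ring A hydroxyl (stereocentre as in 18) | Oc1c(I)c(OCc2ccccc2)c([C@H](CCCCC(C)C)c2c(OCc3ccccc3)cc(O)c(C(=O)C(C)C)c2OCc2ccccc2)c(OCc2ccccc2)c1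
F4 | step 11 | ring A aryl ester: (2R)-2-methylbutanoate of F3 at the ring A hydroxyl | CC[C@@H](C)C(=O)Oc1c(I)c(OCc2ccccc2)c([C@H](CCCCC(C)C)c2c(OCc3ccccc3)cc(O)c(C(=O)C(C)C)c2OCc2ccccc2)c(OCc2ccccc2)c1
F5 | step 13 | bis(2,2-dimethyl-2H-chromene): 28 with C3=C4 double bonds in both pyran rings | CC[C@@H](C)C(=O)c1c(OCc2ccccc2)c([C@H](CCCCC(C)C)c2c(OCc3ccccc3)c3C=CC(C)(C)Oc3c(C(=O)C(C)C)c2OCc2ccccc2)c(OCc2ccccc2)c2C=CC(C)(C)Oc12
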